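**The flat stretch.** Intermediate moves slowly late in the elm run, and that slowness is the handle.

| flask | substrate | remark | time |
|---|---|---|---|
| ash | 0.32 M | run made earlier |  |
| elm | 1.6 M | run made earlier |  |
| south | 0.50 M |  | 15 min |
| south-west | 1.0 M |  | 15 min |
| east | 2.0 M |  | 15 min |

| run | time / min | intermediate / % | target / % |
|---|---|---|---|
| ash | 2.00 | 24 | 9 |
| ash | 4.00 | 27 | 6 |
| ash | 5.00 | 29 | 11 |
| ash | 8.00 | 34 | 12 |
| ash | 10.0 | 39 | 19 |
| elm | 0.667 | 11 | 2 |
| elm | 2.00 | 20 | 3 |
| elm | 4.00 | 26 | 8 |
| elm | 6.00 | 31 | 13 |
| elm | 8.00 | 28 | 13 |
| elm | 10.0 | 32 | 10 |

(each reading ± 2 percentage points)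

- a species is counted by the substrate in it: one side product A counts as two
- the analysis behind the earlier runs scatters by 2 percentage points, standard deviation
- reactions considered so far: intermediate <-> target; target <-> isomer of the product; intermediate -> side product B; substrate + target -> side product A; substrate <-> intermediate
- "hardly changes" means that all values lie within two and a half points (for a concentration: within two and a half percent of the largest)

- [intermediate] at the end for south, south-west, east, in this order
- how the row runs (hardly changes / rises, then falls / rises all the way / falls, then rises / falls all the way)

Elm reads 31 %, 28 % and 32 % of the charge at 6.00 min, 8.00 min and 10.0 min, with a scatter of 2 percentage points. Ash reads 34 % and 39 % at the last two times. So I hold each level out to 15 min, and I average those last two times: ash keeps 36.5 % and elm 30.0 %.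

**Charge penalty.** Work with the fraction kept. The charge penalty is the drop in the natural log of the intermediate fraction per mole per litre of extra charge. Ash and elm give 0.153 M⁻¹. Among the listed steps, substrate + target has two partners, so I look there for a loss that differs with charge.

**Fractions kept.** Start from ash and multiply by the exponential of minus the penalty times the extra charge. My estimate for south is 35.5 %, for south-west 32.9 % and for east 28.2 %. Times the charge, my row is 0.178 M, 0.329 M, 0.564 M.

**Weak link.** Ash may still be rising, so the ash pair is the weak link. Put its last reading alone in place of the pair. The penalty becomes 0.205 M⁻¹. South moves to 0.188 M and east to 0.553 M. In this exponential estimate, charge times kept fraction rises while penalty times charge stays below one, and at east that product is 0.410. The estimated row still rises, and I commit to my first numbers.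

**The forecast.** It gives 0.21 M, 0.39 M, 0.68 M, and says: “The percentage falls only mildly, so the molarity still rises all the way”. Its east value is higher than mine.

    intermediate ⇌ target (K = 0.450, k = 0.00600 s⁻¹)
    target ⇌ isomer of the product (K = 0.740, k = 0.0700 s⁻¹)
    intermediate → side product B (k = 5.20 × 10⁻⁴ s⁻¹)
    substrate + target → side product A (k = 0.00490 M⁻¹ s⁻¹)
    substrate ⇌ intermediate (K = 14.0, k = 0.00260 s⁻¹)

**The flask.** The row is 0.180 M, 0.322 M, 0.538 M and rises all the way, with the forecast 0.142 M above east. South and east give a penalty of 0.193 M⁻¹. The penalty from ash and elm, carried from south to south-west, gives 33.3 %, and south-west holds 32.2 %. In south, intermediate is made 1.69 times as fast as it is used at 3.58 min, but 0.783 times as fast at 15.0 min, so it is falling by then. Its fraction in south stands at 34.9 % at 7.50 min and 35.9 % at 15.0 min.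

The runs stem from a simulated flask from invented constants; noise was put on by code.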